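3 questions are put to a catalysed flask whose product levels off well short of the charge, and 4 earlier runs are there to answer them.

| flask | starting material | free catalyst | time |
|---|---|---|---|
| midnight | 300 mM | 6.00 mM |  |
| dusk | 180 mM | 6.00 mM |  |
| noon | 600 mM | 6.00 mM |  |
| winter | 300 mM | 3.00 mM |  |
| autumn | 300 mM | 6.00 mM | 35 min |

| run | time / min | [product] / mM |
|---|---|---|
| midnight run | 0.97 | 33.9 |
| midnight run | 1.9 | 58.5 |
| midnight run | 2.9 | 70.8 |
| midnight run | 3.9 | 79.4 |
| midnight run | 4.8 | 85.3 |
| midnight run | 5.8 | 87.9 |
| dusk run | 0.97 | 17.6 |
| dusk run | 1.9 | 28.9 |
| dusk run | 2.9 | 36.9 |
| dusk run | 3.9 | 40.6 |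
| dusk run | 4.8 | 42.9 |
| dusk run | 5.8 | 43.6 |
| noon run | 0.97 | 68.9 |
| noon run | 1.9 | 117.7 |
| noon run | 2.9 | 158.9 |
| noon run | 3.9 | 184.5 |
| noon run | 4.8 | 202.0 |
| noon run | 5.8 | 212.6 |
| winter run | 0.97 | 17.3 |
| winter run | 1.9 | 29.9 |
| winter run | 2.9 | 39.5 |
| winter run | 3.9 | 45.6 |
| winter run | 4.8 | 49.7 |
| winter run | 5.8 | 51.7 |

(readings scatter by 0.9 mM)

* reaction order in [starting material] at the outset, round the charge of the midnight run, defined at two percent of the starting material turned into product (one fixed amount of product, the same in the runs compared)
* reaction order in [free catalyst] at the outset, round the charge of the midnight run, defined at two percent of the starting material turned into product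
* product in the autumn run at 35 min, as a share of the starting material charged

- Overall: starting material -> product, with free catalyst as catalyst.
- Constant volume, constant temperature.
- What is held in complexes is read along with the free species.
- An order is taken over about fifteen percent of the charge, up and down.

The first readings, at 0.97 min, stand in for the outset rates, so that noon against dusk gives an order near 1.13 in starting material and midnight against winter one near 0.971 in free catalyst. In the midnight run, the gain over the last step of about two minutes is 0.407 of the gain over the step before, and summing that geometric tail puts the final product at 31.2 % of the charge, which is this reckoning's answer for autumn, a flask with the same recipe. The same sum for the winter run gives 0.389 as ratio and 18.5 % as final share.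

Set the final share of product over the share of the charge that did not become product, and call this the end odds, a selectivity factor between product and whatever else takes the charge. They come to 0.454 for midnight and 0.227 for winter, a ratio of 2.00 for a catalyst ratio of 2.00. Between these two runs, at the one charge of 300 mM, the end odds thus read as proportional to free catalyst, and a final share is recovered from them as odds over one plus odds.

The forecast, “Summing the tail” of midnight, gives orders of 1.08 and 1 and, slightly above this reckoning, 31.5 % for autumn. The flask gives 1.1, 1.0 and 29.9 %.

    free catalyst + starting material ⇌ catalyst-substrate complex, settled at all times (1.170 M⁻¹)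
    catalyst-substrate complex + starting material ⇌ doubly bound catalyst, settled at all times (8.810 M⁻¹)
    doubly bound catalyst → product + catalyst-substrate complex (70.20 min⁻¹)
    starting material → decomposed substrate (0.5496 min⁻¹)
    2 starting material ⇌ idle substrate dimer, settled at all times (7.830 M⁻¹)

The reaction of starting material to decomposed substrate is the main reason the autumn run stops at 29.9 %, since the same run without it reaches 95.1 %. The autumn end odds are therefore 0.427, a little below the 0.454 reckoned from the readings. Scaled by the catalyst ratio of the winter run, they become 0.213, a final share of 17.6 %, and the last winter reading, at 5.8 min, stands at 17.2 % of its charge, still climbing.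

All runs are calculated for substances that don't exist.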